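**Strategy.** Ring B is cut at C5–C6 and C7–C8, which releases C6–C7 as an acetaldehyde enol silane. The key step exploits the aldol pattern O–C6–C7H2–C8(OH)CH3 of ring B and the nucleophilicity of C5 in a ring A C4=C5 alkene. Under TiCl4 the enol silane adds to the C8 methyl ketone (Felkin–Anh control from C9 sets C8) and the new C6 aldehyde is trapped by C5 in a Prins closure. The precursor is a methyl ketone that carries the cyclohexenyl ring A on C9, made by a chiral-imine Michael addition to a linalool-derived nitroalkene. Oxidation, conjugate methylation and dissolving-metal reduction then set C4, C5 and C6.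

Key step: step 9

Remark: atoms are numbered as in labdanes (C1–C10 decalin, C11–C16 side chain, C17 on C8, C18/C19 on C4, C20 on C10); stereocentres left undefined in a SMILES are carried as mixtures and are destroyed later.

Step 1
Reactants: 1 (R)-linalool
Product: 2 (3R)-3-[(tert-butyldimethylsilyl)oxy]-3,7-dimethylocta-1,6-diene
Conditions: TBSOTf, 2,6-lutidine, CH2Cl2, 0 °C
Reagents that add atoms: tert-butyldimethylsilyl triflate, CC(C)(C)[Si](C)(C)OS(=O)(=O)C(F)(F)F
Why: Silylation with a silyl triflate should protect the ionisable tertiary allylic carbinol (C13, taken unchanged from the chiral pool) for the later Lewis-acid and basic steps.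

Step 2
Reactants: 2 silyl ether
Product: 3 (4R)-4-[(tert-butyldimethylsilyl)oxy]-4-methylhex-5-enal
Conditions: O3 (1 equiv, dye end-point), CH2Cl2/MeOH, −78 °C; then Me2S
Reagents that add atoms: ozone, O=[O+][O-]
Why: In this ozonolysis the electron-rich trisubstituted alkene should be cleaved much faster than the hindered monosubstituted vinyl group, so that the aldehyde carbon becomes C9.

Step 3
Reactants: 3 aldehyde; 4 nitroethane
Product: 6 (2E,6R)-6-[(tert-butyldimethylsilyl)oxy]-6-methyl-2-nitroocta-2,7-diene, via nitro alcohol 5 (not isolated)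
Conditions: Et3N (cat.), 25 °C; then MsCl, Et3N, CH2Cl2, 0 °C
Reagents that add atoms: none
Why: A Henry reaction followed by mesylation and E1cB elimination should give the thermodynamically preferred E nitroalkene, in which C9 is the acceptor carbon and C8 carries the latent carbonyl.

Step 4
Reactants: 7 2,6-dimethylcyclohexanone; 8 (S)-1-phenylethylamine
Product: 9 (1S)-N-(2,6-dimethylcyclohexylidene)-1-phenylethan-1-amine
Conditions: TsOH (cat.), toluene, reflux, Dean–Stark
Reagents that add atoms: none
Why: Acid-catalysed condensation with azeotropic removal of water should give the chiral imine of the symmetrical ketone.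

Step 5
Reactants: 9 imine; 6 nitroalkene
Product: 11 (2R)-2-[(3R,6R)-6-[(tert-butyldimethylsilyl)oxy]-6-methyl-2-nitrooct-7-en-3-yl]-2,6-dimethylcyclohexan-1-one, via adduct imine 10 (not isolated)
Conditions: THF, 40 °C; then 20% aq AcOH, 25 °C
Reagents that add atoms: water, O
Why: In this Michael addition of the secondary enamine tautomer (aza-ene type, internal N–H transfer) the more substituted α-carbon should attack anti to the phenyl group of the auxiliary (sets C10), through a compact chair-like transition state with the nitroalkene β-substituent exo (sets C9).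

Step 6
Reactants: 11 nitro ketone
Product: 12 (2R)-2-[(3R,6R)-6-[(tert-butyldimethylsilyl)oxy]-6-methyl-2-nitrooct-7-en-3-yl]-2,6-dimethylcyclohexan-1-ol
Conditions: NaBH4, MeOH, 0 → 25 °C
Reagents that add atoms: none
Why: Borohydride reduction should take the ring ketone and leave the secondary nitro group; the new carbinol centre is removed in the next step.

Step 7
Reactants: 12 nitro alcohol
Product: 13 (3R,6R)-6-[(tert-butyldimethylsilyl)oxy]-3-[(1S)-1,3-dimethylcyclohex-2-en-1-yl]-6-methyl-2-nitrooct-7-ene
Conditions: POCl3, pyridine, 0 → 80 °C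
Reagents that add atoms: none
Why: E2 dehydration through the dichlorophosphate can only give the C4=C5 alkene, because C10 is quaternary and C4 carries the only β-hydrogen.

Step 8
Reactants: 13 nitro alkene
Product: 15 (3R,6R)-6-[(tert-butyldimethylsilyl)oxy]-3-[(1S)-1,3-dimethylcyclohex-2-en-1-yl]-6-methyloct-7-en-2-one, via sodium nitronate 14 (not isolated)
Conditions: NaOMe, MeOH, 0 °C; then aq TiCl3, NH4OAc (pH 5–6), THF, 0 → 25 °C
Reagents that add atoms: water, O
Why: A reductive Nef reaction of the nitronate with titanium trichloride at buffered pH should unveil the C8 methyl ketone without epimerising C9 and without touching the alkenes or the silyl ether.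

Step 9
Reactants: 15 methyl ketone; 16 trimethyl(vinyloxy)silane
Product: 18 4-chloro-13-[(tert-butyldimethylsilyl)oxy]-19-norlabd-14-ene-6,8α-diol (mixture at C4, C5, C6), via aldol adduct 17 (not isolated)
Conditions: 16 (slow addition), TiCl4, 2,6-di-tert-butyl-4-methylpyridine, CH2Cl2, −78 °C; aq NaHCO3
Reagents that add atoms: titanium tetrachloride, Cl[Ti](Cl)(Cl)Cl
Why: Proposed new method: TiCl4 activates the C8 ketone of 15, the enol silane adds through C7 (Mukaiyama aldol) and, after loss of the silyl group, the titanium-bound β-alkoxy aldehyde 17 is attacked at C6 by C5 of the ring A C4=C5 alkene (Prins cyclisation), with the tertiary C4 cation captured by chloride. The closest known reaction type is the tandem Mukaiyama aldol–Prins cyclisation of enol ethers with aldehydes, together with Lewis-acid carbonyl-ene/Prins cyclisations of citronellal-type unsaturated aldehydes; new here are the ketone acceptor, the external acetaldehyde enol silane and the carbocyclic ring. Ring B closes in a 6-exo-trig cation–olefin mode (the attacked C6=O is exocyclic to the forming ring), through C5 because only this gives a tertiary cation and a six-membered ring. C8 is controlled by Felkin–Anh addition to the acyclic ketone, anti to the quaternary C10 substituent on C9, which places the C8 oxygen α and C17 β; C4, C5 and C6 need no control (axial attack on the cyclohexene on the face of the tether should favour the cis fusion) because steps 10 to 12 erase and reset them. The step needs the enol silane to react with the ketone and not with the aldehyde it creates, secured by fast intramolecular trapping of that aldehyde and slow addition of 16, and it needs the tertiary allylic silyl ether to survive, secured by −78 °C and the hindered pyridine base.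

Step 10
Reactants: 18 chloro diol
Product: 20 13-[(tert-butyldimethylsilyl)oxy]-8α-hydroxy-19-norlabda-4,14-dien-6-one, via chloro ketone 19 (not isolated)
Conditions: Dess–Martin periodinane, NaHCO3, CH2Cl2, 0 °C; then DBU, 25 °C
Reagents that add atoms: none
Why: Dess–Martin oxidation of the only secondary alcohol and E1cB loss of HCl from the β-chloro ketone should give the conjugated C4=C5–C6=O enone (isopulegone-to-pulegone type conjugation), which erases the C4, C5 and C6 centres.

Step 11
Reactants: 20 enone
Product: 21 (13R)-13-[(tert-butyldimethylsilyl)oxy]-8α-hydroxylabd-14-en-6-one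
Conditions: Me2CuLi (excess), THF, −78 → −20 °C; aq NH4Cl
Reagents that add atoms: lithium dimethylcuprate, [Li+].C[Cu-]C
Why: Cuprate conjugate addition to the s-cis 2-alkylidene ketone (pulegone type) should complete the C4 gem-dimethyl group, and protonation of the enolate at C5 from the α face, away from the axial C10 and 4β methyl groups, should give the trans ring fusion, which is also the thermodynamic epimer.

Step 12
Reactants: 21 ketone
Product: 22 (13R)-13-[(tert-butyldimethylsilyl)oxy]labd-14-ene-6α,8α-diol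
Conditions: Li, NH3(l), THF, t-BuOH, −78 °C; then NH4Cl
Reagents that add atoms: none
Why: Dissolving-metal reduction should give the thermodynamically preferred equatorial 6α alcohol, whereas hydride reagents would attack the open α face and give the axial 6β epimer.

Step 13
Reactants: 22 silyl ether diol
Product: 23 (13R)-labd-14-ene-6α,8α,13-triol
Conditions: TBAF, THF, 60 °C
Reagents that add atoms: none
Why: Fluoride-mediated desilylation should free the tertiary C13 hydroxyl without affecting the other functions.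

Step 14
Reactants: 23 triol; 24 angelic acid
Product: 26 (13R)-6α-[(Z)-2-methylbut-2-enoyloxy]labd-14-ene-8α,13-diol, via mixed anhydride 25 (not isolated)
Conditions: 24, 2,4,6-trichlorobenzoyl chloride, Et3N, toluene, 25 °C; then 23, toluene, 80 °C
Reagents that add atoms: none
Why: Yamaguchi-type mixed-anhydride acylation should esterify the only secondary hydroxyl (the two tertiary ones are inert), and the absence of a nucleophilic catalyst should prevent Z to E isomerisation of the angelate.

**Compound list**

1 | (R)-linalool, (3R)-3,7-dimethylocta-1,6-dien-3-ol | C=C[C@](C)(O)CCC=C(C)C | starting material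
2 | (3R)-3-[(tert-butyldimethylsilyl)oxy]-3,7-dimethylocta-1,6-diene | C=C[C@](C)(O[Si](C)(C)C(C)(C)C)CCC=C(C)C | intermediate
3 | (4R)-4-[(tert-butyldimethylsilyl)oxy]-4-methylhex-5-enal | C=C[C@](C)(O[Si](C)(C)C(C)(C)C)CCC=O | intermediate
4 | nitroethane | CC[N+](=O)[O-] | starting material
5 | (6R)-6-[(tert-butyldimethylsilyl)oxy]-6-methyl-2-nitrooct-7-en-3-ol (mixture at C2, C3) | C=C[C@](C)(O[Si](C)(C)C(C)(C)C)CCC(O)C(C)[N+](=O)[O-] | intermediate
6 | (2E,6R)-6-[(tert-butyldimethylsilyl)oxy]-6-methyl-2-nitroocta-2,7-diene | C=C[C@](C)(O[Si](C)(C)C(C)(C)C)CC/C=C(\C)[N+](=O)[O-] | intermediate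
7 | 2,6-dimethylcyclohexanone | CC1CCCC(C)C1=O | starting material
8 | (S)-1-phenylethylamine | C[C@H](N)c1ccccc1 | starting material
9 | (1S)-N-(2,6-dimethylcyclohexylidene)-1-phenylethan-1-amine | CC1CCCC(C)C1=N[C@@H](C)c1ccccc1 | intermediate
10 | Michael adduct imine (C9 R, C10 R; mixture at C4 and C8) | C=C[C@](C)(O[Si](C)(C)C(C)(C)C)CC[C@H]([C@@]1(C)CCCC(C)C1=N[C@@H](C)c1ccccc1)C(C)[N+](=O)[O-] | intermediate
11 | (2R)-2-[(3R,6R)-6-[(tert-butyldimethylsilyl)oxy]-6-methyl-2-nitrooct-7-en-3-yl]-2,6-dimethylcyclohexan-1-one (mixture at C4 and C8) | C=C[C@](C)(O[Si](C)(C)C(C)(C)C)CC[C@H]([C@@]1(C)CCCC(C)C1=O)C(C)[N+](=O)[O-] | intermediate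
12 | (2R)-2-[(3R,6R)-6-[(tert-butyldimethylsilyl)oxy]-6-methyl-2-nitrooct-7-en-3-yl]-2,6-dimethylcyclohexan-1-ol (mixture at C4, C5, C8) | C=C[C@](C)(O[Si](C)(C)C(C)(C)C)CC[C@H]([C@@]1(C)CCCC(C)C1O)C(C)[N+](=O)[O-] | intermediate
13 | (3R,6R)-6-[(tert-butyldimethylsilyl)oxy]-3-[(1S)-1,3-dimethylcyclohex-2-en-1-yl]-6-methyl-2-nitrooct-7-ene (mixture at C8) | C=C[C@](C)(O[Si](C)(C)C(C)(C)C)CC[C@H]([C@@]1(C)CCCC(C)=C1)C(C)[N+](=O)[O-] | intermediate
14 | sodium nitronate of 13 | C=C[C@](C)(O[Si](C)(C)C(C)(C)C)CC[C@H]([C@@]1(C)CCCC(C)=C1)C(C)=[N+]([O-])[O-].[Na+] | intermediate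
15 | (3R,6R)-6-[(tert-butyldimethylsilyl)oxy]-3-[(1S)-1,3-dimethylcyclohex-2-en-1-yl]-6-methyloct-7-en-2-one | C=C[C@](C)(O[Si](C)(C)C(C)(C)C)CC[C@H]([C@@]1(C)CCCC(C)=C1)C(C)=O | intermediate
16 | trimethyl(vinyloxy)silane | C=CO[Si](C)(C)C | starting material
17 | (3R,4R,7R)-7-[(tert-butyldimethylsilyl)oxy]-4-[(1S)-1,3-dimethylcyclohex-2-en-1-yl]-3-hydroxy-3,7-dimethylnon-8-enal (formed as its titanium alkoxide) | C=C[C@](C)(O[Si](C)(C)C(C)(C)C)CC[C@H]([C@@]1(C)CCCC(C)=C1)[C@](C)(O)CC=O | intermediate
18 | 4-chloro-13-[(tert-butyldimethylsilyl)oxy]-19-norlabd-14-ene-6,8α-diol (8β-CH3, 9β side chain, 10β-CH3, 13R; mixture at C4, C5, C6) | C=C[C@](C)(O[Si](C)(C)C(C)(C)C)CC[C@@H]1[C@@]2(C)CCCC(C)(Cl)C2C(O)C[C@@]1(C)O | intermediate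
19 | 4-chloro-13-[(tert-butyldimethylsilyl)oxy]-8α-hydroxy-19-norlabd-14-en-6-one (mixture at C4, C5) | C=C[C@](C)(O[Si](C)(C)C(C)(C)C)CC[C@@H]1[C@@]2(C)CCCC(C)(Cl)C2C(=O)C[C@@]1(C)O | intermediate
20 | (13R)-13-[(tert-butyldimethylsilyl)oxy]-8α-hydroxy-19-norlabda-4,14-dien-6-one | C=C[C@](C)(O[Si](C)(C)C(C)(C)C)CC[C@@H]1[C@@]2(C)CCCC(C)=C2C(=O)C[C@@]1(C)O | intermediate
21 | (13R)-13-[(tert-butyldimethylsilyl)oxy]-8α-hydroxylabd-14-en-6-one (5α-H) | C=C[C@](C)(O[Si](C)(C)C(C)(C)C)CC[C@@H]1[C@@]2(C)CCCC(C)(C)[C@@H]2C(=O)C[C@@]1(C)O | intermediate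
22 | (13R)-13-[(tert-butyldimethylsilyl)oxy]labd-14-ene-6α,8α-diol | C=C[C@](C)(O[Si](C)(C)C(C)(C)C)CC[C@@H]1[C@@]2(C)CCCC(C)(C)[C@@H]2[C@@H](O)C[C@@]1(C)O | intermediate
23 | (13R)-labd-14-ene-6α,8α,13-triol | C=C[C@](C)(O)CC[C@@H]1[C@@]2(C)CCCC(C)(C)[C@@H]2[C@@H](O)C[C@@]1(C)O | intermediate
24 | angelic acid, (Z)-2-methylbut-2-enoic acid | C/C=C(/C)C(=O)O | starting material
25 | angelic 2,4,6-trichlorobenzoic anhydride | C/C=C(/C)C(=O)OC(=O)c1c(Cl)cc(Cl)cc1Cl | intermediate
26 | (13R)-6α-[(Z)-2-methylbut-2-enoyloxy]labd-14-ene-8α,13-diol | C=C[C@](C)(O)CC[C@@H]1[C@@]2(C)CCCC(C)(C)[C@@H]2[C@@H](OC(=O)/C(C)=C\C)C[C@@]1(C)O | target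

**Step count.** Total: 14 steps. Longest linear sequence: 13 steps (steps 1–3 and 5–14; step 4 is a one-step branch).

**Steps most likely to fail**

1. Step 9 (proposed new method). The enol silane may oligomerise with the aldehyde it generates, the hindered ketone may not be attacked, or the tertiary allylic silyl ether may ionise under TiCl4. Fallback with known reactions, setting out from 15: aldol addition of the lithium enolate of ethyl acetate (LDA, THF, −78 °C, Felkin–Anh) should give the β-hydroxy ester F1. Reduction with LiAlH4 gives the 1,3-diol F2, and oxidation of its primary alcohol with TEMPO/PhI(OAc)2 gives hydroxy aldehyde 17 as an isolated compound. A separate Lewis-acid Prins cyclisation of 17 (TiCl4, CH2Cl2, −78 °C) then rejoins the route at 18.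

2. Step 5. Addition to the trisubstituted nitroalkene may be sluggish, and the exo/endo placement of the nitroalkene substituent may be poorly controlled, which would erode the C9 configuration. Fallback, setting out from 9: deprotonation with LDA gives the lithium aza-enolate F3, which adds to 6 at −78 °C as a metalloenamine and is hydrolysed through 10 back to 11. Any C9 epimer carried through steps 6 to 8 appears as the C9-epimeric ketone F4, which is equilibrated with DBU (C9 is α to the C8 carbonyl), separated and recycled, coming back at 15.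

3. Step 11. Steric shielding of the tetrasubstituted enone may divert the cuprate to 1,2-addition, or the C8 alkoxide may undergo retro-aldol cleavage. Fallback, setting out from 20: Luche reduction (NaBH4, CeCl3) gives the allylic alcohol F5, hydroxyl-directed Simmons–Smith cyclopropanation (Et2Zn, CH2I2) gives the cyclopropyl carbinol F6, and Dess–Martin oxidation gives the cyclopropyl ketone F7. Li/NH3 then cleaves the exocyclic C5–CH2 bond of F7 (the less substituted carbanion), which delivers the second C4 methyl group and the α-protonated C5, coming back at 21.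

**Further compounds**

F1 | step 9 | ethyl (3R,4R,7R)-7-[(tert-butyldimethylsilyl)oxy]-4-[(1S)-1,3-dimethylcyclohex-2-en-1-yl]-3-hydroxy-3,7-dimethylnon-8-enoate | C=C[C@](C)(O[Si](C)(C)C(C)(C)C)CC[C@H]([C@@]1(C)CCCC(C)=C1)[C@](C)(O)CC(=O)OCC
F2 | step 9 | (3R,4R,7R)-7-[(tert-butyldimethylsilyl)oxy]-4-[(1S)-1,3-dimethylcyclohex-2-en-1-yl]-3,7-dimethylnon-8-ene-1,3-diol | C=C[C@](C)(O[Si](C)(C)C(C)(C)C)CC[C@H]([C@@]1(C)CCCC(C)=C1)[C@](C)(O)CCO
F3 | step 5 | lithium aza-enolate of imine 9 | CC1CCCC(C)=C1N([Li])[C@@H](C)c1ccccc1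
F4 | step 5 | C9 epimer of ketone 15, (3S,6R)-6-[(tert-butyldimethylsilyl)oxy]-3-[(1S)-1,3-dimethylcyclohex-2-en-1-yl]-6-methyloct-7-en-2-one | C=C[C@](C)(O[Si](C)(C)C(C)(C)C)CC[C@@H]([C@@]1(C)CCCC(C)=C1)C(C)=O
F5 | step 11 | (13R)-13-[(tert-butyldimethylsilyl)oxy]-19-norlabda-4,14-diene-6,8α-diol | C=C[C@](C)(O[Si](C)(C)C(C)(C)C)CC[C@@H]1[C@@]2(C)CCCC(C)=C2C(O)C[C@@]1(C)O
F6 | step 11 | 4,5-methano (cyclopropane) derivative of F5 | C=C[C@](C)(O[Si](C)(C)C(C)(C)C)CC[C@@H]1[C@@]2(C)CCCC3(C)CC23C(O)C[C@@]1(C)O
F7 | step 11 | 4,5-methano-13-[(tert-butyldimethylsilyl)oxy]-8α-hydroxy-19-norlabd-14-en-6-one | C=C[C@](C)(O[Si](C)(C)C(C)(C)C)CC[C@@H]1[C@@]2(C)CCCC3(C)CC23C(=O)C[C@@]1(C)O
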